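## Retrosynthetic overview

- The strategy rests on ring B (C5–C10). It carries oxygen at C7 para to the methyl-bearing quaternary C10, with the C8 methyl (C17) and the C9 chain between them, so it is a masked 3-alkyl-2,4-dimethylphenol and C10 can be made by dearomatising C-alkylation.
- Key disconnection C1–C10: ring A (C1–C5, C10) is closed onto the phenol by palladium-catalysed allylic alkylation from a C5-bound C4(CH3)2–C3H=C2H–C1H2 carbonate. Bromine at C6 blocks the other ring carbon next to C5.
- Precursor: 2-bromo-1,3-dimethylbenzene (C5–C10, C17, C20) is coupled with an alkylzinc from (R)-methyl hydrogen 3-methylglutarate (C11–C16, brings C13). After dibromination, one bromine becomes the C7–OH and the other the C5–C4 bond by ester α-arylation with methyl isobutyrate (C3, C4, C18, C19); a (Z)-olefination adds C2 and C1.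
- After closure: hydrogenation sets C5; Li/NH3 reduction with enolate triflation sets C9 and, after triflate reduction, places C7=C8; SeO2 oxidises C17; desilylation and diacetylation finish.
- Ring order: ring B is the arene from the first coupling on; ring A is formed in the key step.

Key step: step 15

Remarks on the chemistry (labdane numbering is used for all ring compounds, arene carbons included):
- The C11–C15 chain is a 3-methylpentane-1,5-diyl unit, one carbon shorter than the chain of citronellol. It is therefore taken from the glutarate half-ester, assumed to be commercial in high enantiomeric purity.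
- The allyl carbonate is made with (Z) geometry so that ionisation gives the anti-configured allyl complex directly. From the (E) isomer that complex is reached only through a palladium σ-bond at the neopentyl carbon C3.
- Both hydroxyl groups are protected as triisopropylsilyl ethers. The aryl ether can be cleaved selectively, and the alkyl ether survives Li/NH3.
- C6 is brominated last, because α-arylation at a carbon flanked by two ortho substituents is not reliable.
- Assumption: the sense of induction of the ligand at C10 cannot be predicted with confidence; the enantiomer used is taken to be the one that favours the 10β-methyl product.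

## Route

Step 1
Reactants: 1 (R)-methyl hydrogen 3-methylglutarate
Product: 3 (S)-4-methyltetrahydro-2H-pyran-2-one, via lithium (S)-5-hydroxy-3-methylpentanoate 2 (not isolated)
Conditions: LiBH4 (2.2 equiv), THF, 0 °C to rt; then 2 M HCl, rt; TsOH (cat.), toluene, 60 °C
Reagents that add atoms: none
Why: Chemoselective borohydride reduction, in which LiBH4 reduces the methyl ester while the lithium carboxylate formed first is inert, and acidification closes the δ-lactone, so the former ester carbon becomes the O–CH2 carbon (later C11) and the stereocentre (later C13) is untouched.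

Step 2
Reactants: 3 (S)-4-methyltetrahydro-2H-pyran-2-one
Product: 4 methyl (R)-5-bromo-3-methylpentanoate
Conditions: anhydrous HBr, MeOH, 0 °C to rt
Reagents that add atoms: hydrogen bromide, Br; methanol, CO
Why: Acid-mediated lactone opening, in which bromide displaces the protonated ring oxygen at the primary O–CH2 carbon and the freed acid undergoes Fischer esterification, the classical route from lactones to ω-bromo esters.

Step 3
Reactants: 4 methyl (R)-5-bromo-3-methylpentanoate; 5 2-bromo-1,3-dimethylbenzene
Product: 7 methyl (S)-5-(2,6-dimethylphenyl)-3-methylpentanoate, via alkylzinc bromide 6 (not isolated)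
Conditions: Zn dust (1.5 equiv), I2 (5 mol%), DMA, 70 °C; then 5, Pd(OAc)2 (2 mol%), SPhos (2-dicyclohexylphosphino-2',6'-dimethoxybiphenyl, 4 mol%), THF, 60 °C
Reagents that add atoms: none
Why: Negishi coupling, in which iodine-activated zinc inserts into the primary C–Br bond without harming the ester and the biarylphosphine–palladium catalyst couples primary alkylzinc halides with aryl bromides bearing two ortho methyl groups, forming C9–C11.

Step 4
Reactants: 7 methyl (S)-5-(2,6-dimethylphenyl)-3-methylpentanoate
Product: 8 methyl (S)-5-(3,5-dibromo-2,6-dimethylphenyl)-3-methylpentanoate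
Conditions: Br2 (2.1 equiv), FeBr3 (5 mol%), CH2Cl2, −10 °C to rt, dark
Reagents that add atoms: bromine, BrBr
Why: Electrophilic aromatic bromination, which should enter twice at the equivalent positions ortho to one methyl and para to the other (future C5 and C7), since the remaining position (future C6) is activated only by the para alkyl group and deactivated by the first bromine; the ester tolerates the HBr formed, which is why this step precedes silylation.

Step 5
Reactants: 8 methyl (S)-5-(3,5-dibromo-2,6-dimethylphenyl)-3-methylpentanoate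
Product: 9 (S)-5-(3,5-dibromo-2,6-dimethylphenyl)-3-methylpentan-1-ol
Conditions: iBu2AlH (2.5 equiv), CH2Cl2, −78 to 0 °C
Reagents that add atoms: none
Why: Hydride reduction of the ester to the primary alcohol (future C15–OH), under which aryl bromides do not react.

Step 6
Reactants: 9 (S)-5-(3,5-dibromo-2,6-dimethylphenyl)-3-methylpentan-1-ol
Product: 12 5-bromo-3-[(S)-5-hydroxy-3-methylpentyl]-2,4-dimethylphenol, via aryllithium lithium alkoxide 10 (not isolated), via lithium aryltrimethoxyborate 11 (not isolated)
Conditions: n-BuLi (2.05 equiv), THF, −78 °C; B(OMe)3 (3 equiv), −78 °C to rt; then 30% H2O2, aq. NaOH, 0 °C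
Reagents that add atoms: hydrogen peroxide, OO
Why: Bromine–lithium exchange, borylation and oxidation, in which the first equivalent of n-BuLi forms the alkoxide, the second exchanges one of the two equivalent bromines (a second exchange on the electron-rich aryllithium is slower), and alkaline peroxide converts the C–B bond into the C7–OH bond.

Step 7
Reactants: 12 5-bromo-3-[(S)-5-hydroxy-3-methylpentyl]-2,4-dimethylphenol
Product: 13 {5-bromo-2,4-dimethyl-3-[(S)-3-methyl-5-(triisopropylsilyloxy)pentyl]phenoxy}triisopropylsilane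
Conditions: iPr3SiOTf (2.5 equiv), 2,6-lutidine, CH2Cl2, 0 °C to rt
Reagents that add atoms: triisopropylsilyl trifluoromethanesulfonate, CC(C)[Si](OS(=O)(=O)C(F)(F)F)(C(C)C)C(C)C
Why: Silyl ether formation with the reactive silyl triflate, which protects the phenol and the primary alcohol in one operation for the basic and hydridic steps that follow.

Step 8
Reactants: 13 {5-bromo-2,4-dimethyl-3-[(S)-3-methyl-5-(triisopropylsilyloxy)pentyl]phenoxy}triisopropylsilane; 14 methyl isobutyrate
Product: 16 methyl 2-methyl-2-{2,4-dimethyl-3-[(S)-3-methyl-5-(triisopropylsilyloxy)pentyl]-5-(triisopropylsilyloxy)phenyl}propanoate, via lithium ester enolate 15 (not isolated)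
Conditions: 14, LiNCy2 (1.3 equiv), toluene, 0 °C; then 13, Pd(dba)2 (bis(dibenzylideneacetone)palladium, 2 mol%), P(tBu)3 (2 mol%), rt
Reagents that add atoms: none
Why: Palladium-catalysed α-arylation of an ester enolate, which forms the quaternary C4 at an aryl bromide (C5) that has only one ortho substituent (the C10 methyl) and is established for methyl isobutyrate with ortho-substituted aryl bromides.

Step 9
Reactants: 16 methyl 2-methyl-2-{2,4-dimethyl-3-[(S)-3-methyl-5-(triisopropylsilyloxy)pentyl]-5-(triisopropylsilyloxy)phenyl}propanoate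
Product: 17 2-methyl-2-{2,4-dimethyl-3-[(S)-3-methyl-5-(triisopropylsilyloxy)pentyl]-5-(triisopropylsilyloxy)phenyl}propanal
Conditions: iBu2AlH (1.1 equiv), CH2Cl2, −78 °C; MeOH quench at −78 °C
Reagents that add atoms: none
Why: Partial hydride reduction of the ester to the aldehyde (C3), favoured because the aluminium hemiacetal of this α-quaternary ester is stable at −78 °C and collapses only on work-up.

Step 10
Reactants: 17 2-methyl-2-{2,4-dimethyl-3-[(S)-3-methyl-5-(triisopropylsilyloxy)pentyl]-5-(triisopropylsilyloxy)phenyl}propanal; 18 methyl bis(2,2,2-trifluoroethyl)phosphonoacetate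
Product: 20 methyl (Z)-4-methyl-4-{2,4-dimethyl-3-[(S)-3-methyl-5-(triisopropylsilyloxy)pentyl]-5-(triisopropylsilyloxy)phenyl}pent-2-enoate, via potassium phosphonate carbanion 19 (not isolated)
Conditions: 18, KN(SiMe3)2, 18-crown-6, THF, −78 °C; then 17, −78 °C
Reagents that add atoms: none
Why: Still–Gennari olefination, whose electron-poor trifluoroethyl phosphonate eliminates fast from the kinetically formed adduct and so should give the (Z)-enoate, also from α-quaternary aldehydes; it adds C2 and C1.

Step 11
Reactants: 20 methyl (Z)-4-methyl-4-{2,4-dimethyl-3-[(S)-3-methyl-5-(triisopropylsilyloxy)pentyl]-5-(triisopropylsilyloxy)phenyl}pent-2-enoate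
Product: 21 (Z)-4-methyl-4-{2,4-dimethyl-3-[(S)-3-methyl-5-(triisopropylsilyloxy)pentyl]-5-(triisopropylsilyloxy)phenyl}pent-2-en-1-ol
Conditions: iBu2AlH (2.5 equiv), CH2Cl2, −78 °C
Reagents that add atoms: none
Why: 1,2-Reduction of the enoate by the aluminium hydride, which gives the allylic alcohol without touching the (Z)-alkene.

Step 12
Reactants: 21 (Z)-4-methyl-4-{2,4-dimethyl-3-[(S)-3-methyl-5-(triisopropylsilyloxy)pentyl]-5-(triisopropylsilyloxy)phenyl}pent-2-en-1-ol
Product: 22 methyl (Z)-4-methyl-4-{2,4-dimethyl-3-[(S)-3-methyl-5-(triisopropylsilyloxy)pentyl]-5-(triisopropylsilyloxy)phenyl}pent-2-en-1-yl carbonate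
Conditions: ClCO2Me, pyridine, CH2Cl2, 0 °C
Reagents that add atoms: methyl chloroformate, COC(=O)Cl
Why: Acylation of the primary allylic alcohol by the chloroformate, which installs the leaving group for the allylic ionisation.

Step 13
Reactants: 22 methyl (Z)-4-methyl-4-{2,4-dimethyl-3-[(S)-3-methyl-5-(triisopropylsilyloxy)pentyl]-5-(triisopropylsilyloxy)phenyl}pent-2-en-1-yl carbonate
Product: 23 methyl (Z)-4-{5-hydroxy-2,4-dimethyl-3-[(S)-3-methyl-5-(triisopropylsilyloxy)pentyl]phenyl}-4-methylpent-2-en-1-yl carbonate
Conditions: KHF2 (2.5 equiv), MeOH, rt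
Reagents that add atoms: none
Why: Selective desilylation, since bifluoride in methanol cleaves aryl silyl ethers (phenoxide as leaving group) at room temperature while primary alkyl silyl ethers and the carbonate persist.

Step 14
Reactants: 23 methyl (Z)-4-{5-hydroxy-2,4-dimethyl-3-[(S)-3-methyl-5-(triisopropylsilyloxy)pentyl]phenyl}-4-methylpent-2-en-1-yl carbonate
Product: 24 methyl (Z)-4-{6-bromo-5-hydroxy-2,4-dimethyl-3-[(S)-3-methyl-5-(triisopropylsilyloxy)pentyl]phenyl}-4-methylpent-2-en-1-yl carbonate
Conditions: NBS (1.05 equiv), iPr2NH (10 mol%), CH2Cl2, 0 °C, dark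
Reagents that add atoms: N-bromosuccinimide, O=C1CCC(=O)N1Br
Why: Amine-promoted electrophilic ortho-bromination of a phenol, directed to C6 because it is the only unsubstituted ring carbon and lies ortho to the hydroxyl, while the hindered allylic-carbonate alkene is far less nucleophilic than the phenol ring.

Step 15
Reactants: 24 methyl (Z)-4-{6-bromo-5-hydroxy-2,4-dimethyl-3-[(S)-3-methyl-5-(triisopropylsilyloxy)pentyl]phenyl}-4-methylpent-2-en-1-yl carbonate
Product: 25 6-bromo-15-(triisopropylsilyloxy)labda-2,5,8-trien-7-one (10β-methyl, 13S)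
Conditions: [Pd(C3H5)Cl]2 (2.5 mol%), trans-N,N'-bis[2-(diphenylphosphino)benzoyl]cyclohexane-1,2-diamine (7.5 mol%, enantiomer chosen for the (10R)-dienone), degassed CH2Cl2 (0.01 M), rt
Reagents that add atoms: none
Why: Proposed new method: zerovalent palladium, formed from [Pd(C3H5)Cl]2 and the bisphosphine, ionises the (Z)-allyl carbonate with loss of CO2 to the anti-configured η3-allyl complex of divalent palladium, and the methoxide set free deprotonates the phenol. The phenolate attacks the unsubstituted allyl terminus C1 through its para carbon C10 on the allyl face away from the metal, which forms C1–C10, closes ring A (C1, C2, C3, C4, C5, C10) in a six-membered closure that takes all three allyl carbons into the ring and leaves the cis C2=C3 alkene, and turns ring B into a cross-conjugated cyclohexa-2,5-dienone. The closest known reactions are the palladium- and iridium-catalysed intramolecular asymmetric allylic dearomatisations of para-substituted phenols to spirocyclohexadienones and Tsuji–Trost alkylations of prochiral enolates; a fused closure onto a methyl-bearing para carbon goes beyond them. The new quaternary centre C10 is set by the chiral ligand, which decides over which face of the planar phenolate the tethered allyl–palladium unit folds, C13 being too remote to interfere. The step needs attack through C10 and not through oxygen, C8 or C6: oxygen and C8 cannot reach C1 in a strain-free ring, O-allylation between two molecules is reversible under the catalyst, and C6 is blocked by bromine, which also lowers its nucleophilicity and whose hindered, electron-rich C–Br bond should not add to an arylphosphine complex of zerovalent palladium at room temperature. The flanking C6–Br and C10–CH3 hold the C4 arm out of the ring plane, which places the allyl unit above C10.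

Step 16
Reactants: 25 6-bromo-15-(triisopropylsilyloxy)labda-2,5,8-trien-7-one
Product: 26 15-(triisopropylsilyloxy)labd-8-en-7-one (5α-H, 10β-methyl, 13S)
Conditions: H2 (1 atm), 10% palladium on carbon, Et3N (2 equiv), EtOAc, rt
Reagents that add atoms: none
Why: Heterogeneous hydrogenation with hydrogenolysis, which cleaves C–Br and saturates the cis C2=C3 alkene and the trisubstituted C5=C6 enone alkene while the tetrasubstituted C8=C9 enone stays; hydrogen should reach C5 from the face opposite the C10 methyl and the axial C4 methyl, as in 4,4-dimethyl-5-ene steroids, which sets the trans ring fusion.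

Step 17
Reactants: 26 15-(triisopropylsilyloxy)labd-8-en-7-one
Product: 28 15-(triisopropylsilyloxy)labd-7-en-7-yl trifluoromethanesulfonate, via lithium enolate 27 (not isolated)
Conditions: Li (2.2 equiv), NH3(l)/THF, t-BuOH (1.0 equiv), −78 °C; evaporate NH3; then PhNTf2, THF, −78 °C to rt
Reagents that add atoms: N-phenylbis(trifluoromethanesulfonimide), O=S(=O)(N(c1ccccc1)S(=O)(=O)C(F)(F)F)C(F)(F)F
Why: Dissolving-metal (Birch-type) enone reduction with enolate trapping, in which C9 is protonated axially, anti to the C10 methyl, so that the chain becomes equatorial (9α-H), and the regiodefined C7=C8 lithium enolate is sulfonylated on oxygen.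

Step 18
Reactants: 28 15-(triisopropylsilyloxy)labd-7-en-7-yl trifluoromethanesulfonate
Product: 29 15-(triisopropylsilyloxy)labd-7-ene
Conditions: Pd(OAc)2 (5 mol%), PPh3 (10 mol%), HCO2H, n-Bu3N, DMF, 60 °C
Reagents that add atoms: none
Why: Palladium-catalysed reduction of an enol triflate by formate (oxidative addition, formate exchange, decarboxylation, reductive elimination), which replaces C7–O by C7–H and fixes the C7=C8 alkene.

Step 19
Reactants: 29 15-(triisopropylsilyloxy)labd-7-ene
Product: 30 15-(triisopropylsilyloxy)labd-7-en-17-ol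
Conditions: SeO2 (0.5 equiv), t-BuOOH (3 equiv), CH2Cl2, rt
Reagents that add atoms: selenium dioxide, O=[Se]=O (delivers the oxygen); tert-butyl hydroperoxide, CC(C)(C)OO (reoxidises selenium, net oxygen source)
Why: Selenium dioxide allylic oxidation (ene reaction at the less substituted alkene carbon C7, then [2,3]-sigmatropic shift), which on a trisubstituted alkene oxidises a group on the more substituted carbon C8 and prefers the methyl over the hindered tertiary C9–H, as known for drim-7-enes, so the C17 alcohol is expected with the alkene back at C7=C8.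

Step 20
Reactants: 30 15-(triisopropylsilyloxy)labd-7-en-17-ol
Product: 31 labd-7-ene-15,17-diol
Conditions: Bu4NF, THF, rt
Reagents that add atoms: none
Why: Fluoride-induced cleavage of the primary silyl ether, driven by the strength of the Si–F bond.

Step 21
Reactants: 31 labd-7-ene-15,17-diol
Product: 32 (5S,9R,10S,13S)-labd-7-ene-15,17-diyl diacetate (CNP0294037.1)
Conditions: Ac2O, pyridine, DMAP (cat.), CH2Cl2, rt
Reagents that add atoms: acetic anhydride, CC(=O)OC(C)=O
Why: Nucleophile-catalysed acetylation of both primary hydroxyl groups, which touches no stereocentre.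

## Compound list

1 | (R)-methyl hydrogen 3-methylglutarate | C[C@H](CC(=O)O)CC(=O)OC | starting material
2 | lithium (S)-5-hydroxy-3-methylpentanoate (in-flask species) | C[C@H](CC(=O)[O-])CCO.[Li+] | intermediate
3 | (S)-4-methyltetrahydro-2H-pyran-2-one | C[C@@H]1CC(=O)OCC1 | intermediate
4 | methyl (R)-5-bromo-3-methylpentanoate | C[C@@H](CCBr)CC(=O)OC | intermediate
5 | 2-bromo-1,3-dimethylbenzene | Cc1cccc(C)c1Br | starting material
6 | [(R)-5-methoxy-3-methyl-5-oxopentyl]zinc bromide (in-flask species) | C[C@@H](CC[Zn]Br)CC(=O)OC | intermediate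
7 | methyl (S)-5-(2,6-dimethylphenyl)-3-methylpentanoate | C[C@@H](CCc1c(C)cccc1C)CC(=O)OC | intermediate
8 | methyl (S)-5-(3,5-dibromo-2,6-dimethylphenyl)-3-methylpentanoate | C[C@@H](CCc1c(C)c(Br)cc(Br)c1C)CC(=O)OC | intermediate
9 | (S)-5-(3,5-dibromo-2,6-dimethylphenyl)-3-methylpentan-1-ol | C[C@@H](CCc1c(C)c(Br)cc(Br)c1C)CCO | intermediate
10 | lithium (S)-5-(3-bromo-5-lithio-2,6-dimethylphenyl)-3-methylpentan-1-olate (in-flask species) | C[C@@H](CCc1c(C)c(Br)cc([Li])c1C)CCO[Li] | intermediate
11 | lithium aryltrimethoxyborate derived from 10 (in-flask species) | C[C@@H](CCc1c(C)c(Br)cc([B-](OC)(OC)OC)c1C)CCO[Li].[Li+] | intermediate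
12 | 5-bromo-3-[(S)-5-hydroxy-3-methylpentyl]-2,4-dimethylphenol | C[C@@H](CCc1c(C)c(Br)cc(O)c1C)CCO | intermediate
13 | {5-bromo-2,4-dimethyl-3-[(S)-3-methyl-5-(triisopropylsilyloxy)pentyl]phenoxy}triisopropylsilane | C[C@@H](CCc1c(C)c(Br)cc(O[Si](C(C)C)(C(C)C)C(C)C)c1C)CCO[Si](C(C)C)(C(C)C)C(C)C | intermediate
14 | methyl isobutyrate | COC(=O)C(C)C | starting material
15 | lithium enolate of methyl isobutyrate (in-flask species) | COC(O[Li])=C(C)C | intermediate
16 | methyl 2-methyl-2-{2,4-dimethyl-3-[(S)-3-methyl-5-(triisopropylsilyloxy)pentyl]-5-(triisopropylsilyloxy)phenyl}propanoate | C[C@@H](CCc1c(C)c(C(C)(C)C(=O)OC)cc(O[Si](C(C)C)(C(C)C)C(C)C)c1C)CCO[Si](C(C)C)(C(C)C)C(C)C | intermediate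
17 | 2-methyl-2-{2,4-dimethyl-3-[(S)-3-methyl-5-(triisopropylsilyloxy)pentyl]-5-(triisopropylsilyloxy)phenyl}propanal | C[C@@H](CCc1c(C)c(C(C)(C)C=O)cc(O[Si](C(C)C)(C(C)C)C(C)C)c1C)CCO[Si](C(C)C)(C(C)C)C(C)C | intermediate
18 | methyl bis(2,2,2-trifluoroethyl)phosphonoacetate | COC(=O)CP(=O)(OCC(F)(F)F)OCC(F)(F)F | starting material
19 | potassium salt of the carbanion of 18 (in-flask species) | COC(=O)[CH-]P(=O)(OCC(F)(F)F)OCC(F)(F)F.[K+] | intermediate
20 | methyl (Z)-4-methyl-4-{2,4-dimethyl-3-[(S)-3-methyl-5-(triisopropylsilyloxy)pentyl]-5-(triisopropylsilyloxy)phenyl}pent-2-enoate | C[C@@H](CCc1c(C)c(C(C)(C)/C=C\C(=O)OC)cc(O[Si](C(C)C)(C(C)C)C(C)C)c1C)CCO[Si](C(C)C)(C(C)C)C(C)C | intermediate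
21 | (Z)-4-methyl-4-{2,4-dimethyl-3-[(S)-3-methyl-5-(triisopropylsilyloxy)pentyl]-5-(triisopropylsilyloxy)phenyl}pent-2-en-1-ol | C[C@@H](CCc1c(C)c(C(C)(C)/C=C\CO)cc(O[Si](C(C)C)(C(C)C)C(C)C)c1C)CCO[Si](C(C)C)(C(C)C)C(C)C | intermediate
22 | methyl (Z)-4-methyl-4-{2,4-dimethyl-3-[(S)-3-methyl-5-(triisopropylsilyloxy)pentyl]-5-(triisopropylsilyloxy)phenyl}pent-2-en-1-yl carbonate | C[C@@H](CCc1c(C)c(C(C)(C)/C=C\COC(=O)OC)cc(O[Si](C(C)C)(C(C)C)C(C)C)c1C)CCO[Si](C(C)C)(C(C)C)C(C)C | intermediate
23 | methyl (Z)-4-{5-hydroxy-2,4-dimethyl-3-[(S)-3-methyl-5-(triisopropylsilyloxy)pentyl]phenyl}-4-methylpent-2-en-1-yl carbonate | C[C@@H](CCc1c(C)c(C(C)(C)/C=C\COC(=O)OC)cc(O)c1C)CCO[Si](C(C)C)(C(C)C)C(C)C | intermediate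
24 | methyl (Z)-4-{6-bromo-5-hydroxy-2,4-dimethyl-3-[(S)-3-methyl-5-(triisopropylsilyloxy)pentyl]phenyl}-4-methylpent-2-en-1-yl carbonate (cyclisation precursor) | C[C@@H](CCc1c(C)c(C(C)(C)/C=C\COC(=O)OC)c(Br)c(O)c1C)CCO[Si](C(C)C)(C(C)C)C(C)C | intermediate
25 | 6-bromo-15-(triisopropylsilyloxy)labda-2,5,8-trien-7-one | CC1=C(CC[C@H](C)CCO[Si](C(C)C)(C(C)C)C(C)C)[C@@]2(C)CC=CC(C)(C)C2=C(Br)C1=O | intermediate
26 | 15-(triisopropylsilyloxy)labd-8-en-7-one (5α-H) | C[C@@H](CCC1=C(C)C(=O)C[C@H]2C(C)(C)CCC[C@]12C)CCO[Si](C(C)C)(C(C)C)C(C)C | intermediate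
27 | lithium 15-(triisopropylsilyloxy)labd-7-en-7-olate (in-flask species) | C[C@@H](CC[C@H]1C(C)=C(O[Li])C[C@H]2C(C)(C)CCC[C@]12C)CCO[Si](C(C)C)(C(C)C)C(C)C | intermediate
28 | 15-(triisopropylsilyloxy)labd-7-en-7-yl trifluoromethanesulfonate | C[C@@H](CC[C@H]1C(C)=C(OS(=O)(=O)C(F)(F)F)C[C@H]2C(C)(C)CCC[C@]12C)CCO[Si](C(C)C)(C(C)C)C(C)C | intermediate
29 | 15-(triisopropylsilyloxy)labd-7-ene | C[C@@H](CC[C@H]1C(C)=CC[C@H]2C(C)(C)CCC[C@]12C)CCO[Si](C(C)C)(C(C)C)C(C)C | intermediate
30 | 15-(triisopropylsilyloxy)labd-7-en-17-ol | C[C@@H](CC[C@H]1C(CO)=CC[C@H]2C(C)(C)CCC[C@]12C)CCO[Si](C(C)C)(C(C)C)C(C)C | intermediate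
31 | labd-7-ene-15,17-diol | C[C@@H](CC[C@H]1C(CO)=CC[C@H]2C(C)(C)CCC[C@]12C)CCO | intermediate
32 | (5S,9R,10S,13S)-labd-7-ene-15,17-diyl diacetate (CNP0294037.1) | CC(=O)OCC[C@@H](C)CC[C@H]1C(COC(C)=O)=CC[C@H]2C(C)(C)CCC[C@]12C | target

## Step count and risks

Total step count: 21. Longest linear sequence: 21 steps (from 1; compounds 5, 14 and 18 enter as purchased materials).

Steps most likely to fail:

1. Step 15 (the proposed new method).
   - What may go wrong: the anti-configured allyl complex may relax to the syn form before C10 attacks, after which only reversible O-allylation between two molecules remains open. Attack through C6 may compete. Face discrimination at the phenolate by the ligand may be weak, which would give C10 epimers that differ only through the distant C13.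
   - Fallback, from 21 back to 26, by known chemistry: the (Z)-allylic alcohol 21 would be hydrogenated (H2, PtO2, EtOAc) to the saturated bis-silyl alcohol F1 and converted with MsCl/Et3N into the mesylate F2. The aryl silyl ether would be cleaved with KHF2 in MeOH to give the phenol mesylate F3, and C6 brominated with NBS to give the bromophenol mesylate F4. KOtBu in t-BuOH/THF would then close ring A by the long-known base-mediated para-alkylation of a phenolate by a tethered primary sulfonate (Ar2-6 participation), giving 6-bromo-15-(triisopropylsilyloxy)labda-5,8-dien-7-one F5. No chiral reagent is involved, so both C10 epimers form; they are diastereomers through C13 and would have to be separated by chromatography. Hydrogenation of the correct epimer under the conditions of step 16 returns to 26.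

2. Step 14.
   - What may go wrong: bromine transfer to C6 may be slowed by the two flanking groups (hydroxyl and the tertiary C4 arm, itself buttressed by the C10 methyl), so that ipso attack at the methyl-bearing C10 with onward benzylic bromination, or addition to the C2=C3 alkene, takes over.
   - Fallback, from 23 back to 26, with a smaller blocking atom that is also inert to zerovalent palladium: phenol 23 would be chlorinated at C6 with NCS (iPr2NH cat., CH2Cl2) to the chlorophenol carbonate F6. Cyclisation under the conditions of step 15 would give 6-chloro-15-(triisopropylsilyloxy)labda-2,5,8-trien-7-one F7. Hydrogenation over palladium on carbon with Et3N under raised hydrogen pressure would remove chlorine and saturate C2=C3 and C5=C6, returning to 26.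

3. Step 19.
   - What may go wrong: hydrogen abstraction may occur at C9–H instead of the C17 methyl, and the allylic alcohol may be oxidised on to the enal.
   - Fallback, from 29 back to 30: mCPBA would epoxidise 29 from the face opposite the C10 methyl to the 7α,8α-epoxide F8. Al(OiPr)3 in hot toluene would isomerise it, with proton loss from the C17 methyl, to 15-(triisopropylsilyloxy)labd-8(17)-en-7α-ol F9. Catalytic O3ReOSiPh3 would then effect the 1,3-transposition of this allylic alcohol towards the more substituted ring alkene and the primary alcohol, which is 30.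

Further compounds
F1 | step 15 | 4-methyl-4-{2,4-dimethyl-3-[(S)-3-methyl-5-(triisopropylsilyloxy)pentyl]-5-(triisopropylsilyloxy)phenyl}pentan-1-ol | C[C@@H](CCc1c(C)c(C(C)(C)CCCO)cc(O[Si](C(C)C)(C(C)C)C(C)C)c1C)CCO[Si](C(C)C)(C(C)C)C(C)C
F2 | step 15 | methanesulfonate of F1 | C[C@@H](CCc1c(C)c(C(C)(C)CCCOS(C)(=O)=O)cc(O[Si](C(C)C)(C(C)C)C(C)C)c1C)CCO[Si](C(C)C)(C(C)C)C(C)C
F3 | step 15 | 4-{5-hydroxy-2,4-dimethyl-3-[(S)-3-methyl-5-(triisopropylsilyloxy)pentyl]phenyl}-4-methylpentyl methanesulfonate | C[C@@H](CCc1c(C)c(C(C)(C)CCCOS(C)(=O)=O)cc(O)c1C)CCO[Si](C(C)C)(C(C)C)C(C)C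
F4 | step 15 | 4-{6-bromo-5-hydroxy-2,4-dimethyl-3-[(S)-3-methyl-5-(triisopropylsilyloxy)pentyl]phenyl}-4-methylpentyl methanesulfonate | C[C@@H](CCc1c(C)c(C(C)(C)CCCOS(C)(=O)=O)c(Br)c(O)c1C)CCO[Si](C(C)C)(C(C)C)C(C)C
F5 | step 15 | 6-bromo-15-(triisopropylsilyloxy)labda-5,8-dien-7-one (10β-methyl epimer) | CC1=C(CC[C@H](C)CCO[Si](C(C)C)(C(C)C)C(C)C)[C@@]2(C)CCCC(C)(C)C2=C(Br)C1=O
F6 | step 14 | methyl (Z)-4-{6-chloro-5-hydroxy-2,4-dimethyl-3-[(S)-3-methyl-5-(triisopropylsilyloxy)pentyl]phenyl}-4-methylpent-2-en-1-yl carbonate | C[C@@H](CCc1c(C)c(C(C)(C)/C=C\COC(=O)OC)c(Cl)c(O)c1C)CCO[Si](C(C)C)(C(C)C)C(C)C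
F7 | step 14 | 6-chloro-15-(triisopropylsilyloxy)labda-2,5,8-trien-7-one | CC1=C(CC[C@H](C)CCO[Si](C(C)C)(C(C)C)C(C)C)[C@@]2(C)CC=CC(C)(C)C2=C(Cl)C1=O
F8 | step 19 | 7α,8α-epoxy-15-(triisopropylsilyloxy)labdane | C[C@@H](CC[C@H]1[C@]2(C)O[C@@H]2C[C@H]3C(C)(C)CCC[C@]13C)CCO[Si](C(C)C)(C(C)C)C(C)C
F9 | step 19 | 15-(triisopropylsilyloxy)labd-8(17)-en-7α-ol | C[C@@H](CC[C@H]1C(=C)[C@H](O)C[C@H]2C(C)(C)CCC[C@]12C)CCO[Si](C(C)C)(C(C)C)C(C)C
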